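**Assumption:** the target, 2-hydroxy-5-methoxy-3-pentadecyl-1,4-benzoquinone, has no stereocentre and is achiral, so "single enantiomer" is taken to mean the compound exactly as drawn.

## Retrosynthetic overview

- The free hydroxyl is unmasked last from a tert-butyl ether, so hydroxy and methoxy are never both methyl ethers and no selective demethylation is needed.
- The quinone ring is not derived from an arene: it is the only ring formed, made in step 3 by thermal four-to-six ring expansion (Moore rearrangement) of a 4-hydroxy-4-(methoxyethynyl)cyclobutenone.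
- That cyclobutenone comes from 1,2-addition of lithium methoxyacetylide to 3-tert-butoxy-4-pentadecylcyclobutenedione, which fixes the chain next to the masked hydroxyl and the methoxy para to it.
- The cyclobutenedione comes from purchased di-tert-butyl squarate (four-membered ring bought) and a pentadecyl Grignard reagent.

## Route

Step 1
Reactants: 1 1-bromopentadecane; 2 di-tert-butyl squarate (3,4-di-tert-butoxycyclobut-3-ene-1,2-dione)
Product: 6 3-tert-butoxy-4-pentadecylcyclobut-3-ene-1,2-dione, via pentadecylmagnesium bromide 3 (not isolated), via bromomagnesium alkoxide adduct 4 (not isolated), via tertiary trifluoroacetate 5 (not isolated)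
Conditions: 1 (1.1 equiv), Mg, THF, reflux; added to 2, THF, −78 °C; (CF3CO)2O (1.3 equiv), −78 to 0 °C; cold H2O, Et2O extraction
Reagents that add atoms: none
Why: Grignard 1,2-addition to one squarate carbonyl followed by O-trifluoroacetylation triggers the established squarate 1,3-carbonyl transposition, in which ionisation gives an alkoxy-stabilised cyclobutenyl cation that sheds the tert-butyl group from the oxocarbenium oxygen as isobutene, leaving one vinylogous tert-butyl ester and no stereocentre.

Step 2
Reactants: 6 3-tert-butoxy-4-pentadecylcyclobut-3-ene-1,2-dione; 7 2-chloro-1,1-dimethoxyethane (chloroacetaldehyde dimethyl acetal)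
Product: 9 racemic 3-tert-butoxy-4-hydroxy-4-(methoxyethynyl)-2-pentadecylcyclobut-2-en-1-one, via lithium methoxyacetylide 8 (not isolated)
Conditions: 7 (1.5 equiv), LiNEt2 (4.5 equiv; from Et2NH, n-BuLi), THF, 0 °C to rt; cooled to −78 °C, 6 added slowly; aq NH4Cl at −78 °C; used crude, kept acid-free
Reagents that add atoms: none
Why: Acetylide 1,2-addition (the acetylide arises by double elimination and deprotonation of the chloroacetal) goes to the ketone-like carbonyl next to the tert-butoxy carbon because the other carbonyl is deactivated as a vinylogous ester; the new carbinol centre forms racemic and is erased in step 3.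

Step 3
Reactants: 9 racemic 3-tert-butoxy-4-hydroxy-4-(methoxyethynyl)-2-pentadecylcyclobut-2-en-1-one
Product: 12 2-tert-butoxy-5-methoxy-3-pentadecylcyclohexa-2,5-diene-1,4-dione, via Z-enynylketene 10 (not isolated), via aryl diradical 11 (not isolated)
Conditions: toluene (0.02 M, degassed), 100 °C, 1–2 h
Reagents that add atoms: none
Why: Moore rearrangement, in which conrotatory 4π ring opening with the hydroxyl rotating outward puts the alkynyl group cis to the ketene, the ketene carbon closes onto the methoxy-bearing alkyne carbon to a six-membered diradical, and transfer of the hydroxyl hydrogen to the ring carbon radical gives the quinone with the substitution pattern dictated by the cyclobutenone; no stereocentre is present.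

Step 4
Reactants: 12 2-tert-butoxy-5-methoxy-3-pentadecylcyclohexa-2,5-diene-1,4-dione
Product: 13 2-hydroxy-5-methoxy-3-pentadecylcyclohexa-2,5-diene-1,4-dione (target)
Conditions: CF3CO2H, CH2Cl2, 0 °C to rt
Reagents that add atoms: none
Why: Acidolysis of the tert-butyl vinylogous ester by alkyl–oxygen cleavage (tert-butyl cation lost as isobutene) frees the hydroxyquinone, while the methyl vinylogous ester is inert to anhydrous acid, so the hydroxy/methoxy placement is unambiguous.

## Compound list

1 | 1-bromopentadecane | CCCCCCCCCCCCCCCBr | starting material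
2 | di-tert-butyl squarate (3,4-di-tert-butoxycyclobut-3-ene-1,2-dione) | CC(C)(C)OC1=C(OC(C)(C)C)C(=O)C1=O | starting material
3 | pentadecylmagnesium bromide | CCCCCCCCCCCCCCC[Mg]Br | intermediate
4 | bromomagnesium 2,3-di-tert-butoxy-4-oxo-1-pentadecylcyclobut-2-en-1-olate (racemic) | CCCCCCCCCCCCCCCC1(O[Mg]Br)C(OC(C)(C)C)=C(OC(C)(C)C)C1=O | intermediate
5 | 2,3-di-tert-butoxy-4-oxo-1-pentadecylcyclobut-2-en-1-yl trifluoroacetate (racemic) | CCCCCCCCCCCCCCCC1(OC(=O)C(F)(F)F)C(OC(C)(C)C)=C(OC(C)(C)C)C1=O | intermediate
6 | 3-tert-butoxy-4-pentadecylcyclobut-3-ene-1,2-dione | CCCCCCCCCCCCCCCC1=C(OC(C)(C)C)C(=O)C1=O | intermediate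
7 | 2-chloro-1,1-dimethoxyethane | COC(CCl)OC | starting material
8 | lithium methoxyacetylide | [Li]C#COC | intermediate
9 | 3-tert-butoxy-4-hydroxy-4-(methoxyethynyl)-2-pentadecylcyclobut-2-en-1-one (racemic) | CCCCCCCCCCCCCCCC1=C(OC(C)(C)C)C(O)(C#COC)C1=O | intermediate
10 | (3Z)-3-tert-butoxy-4-hydroxy-6-methoxy-2-pentadecylhexa-1,3-dien-5-yn-1-one (ketene; alkynyl cis to the ketene carbon) | CCCCCCCCCCCCCCCC(=C=O)/C(OC(C)(C)C)=C(/O)C#COC | intermediate
11 | 3-tert-butoxy-4-hydroxy-6-methoxy-2-pentadecylphenoxyl-5-yl diradical (oxygen radical on C1, carbon radical at C5) | CCCCCCCCCCCCCCCC1=C(OC(C)(C)C)C(O)=[C]C(OC)=C1[O] | intermediate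
12 | 2-tert-butoxy-5-methoxy-3-pentadecylcyclohexa-2,5-diene-1,4-dione | CCCCCCCCCCCCCCCC1=C(OC(C)(C)C)C(=O)C=C(OC)C1=O | intermediate
13 | 2-hydroxy-5-methoxy-3-pentadecylcyclohexa-2,5-diene-1,4-dione | CCCCCCCCCCCCCCCC1=C(O)C(=O)C=C(OC)C1=O | target

## Step count and risk

Total step count: 4. Longest linear sequence: 4 steps (1 and 2 to 13; 7 enters at step 2).

**Most likely to fail, first: step 3.** The ketene may close in the five-membered mode onto the electron-rich ynol ether carbon to give an alkylidene cyclopentenedione, or the carbinol may decompose. Fallback: abandon the ring expansion and set out from 1. Commercial 1,2,4,5-tetramethoxybenzene is lithiated between two methoxy groups (n-BuLi, THF, 0 °C) and alkylated with 1 to give 1,2,4,5-tetramethoxy-3-pentadecylbenzene F1. Oxidative demethylation with (NH4)2Ce(NO3)6 in MeCN/H2O gives 2,5-dimethoxy-3-pentadecylcyclohexa-2,5-diene-1,4-dione F2. Acid mono-hydrolysis (70% HClO4, dioxane, rt), which I recall as precedented for 3-alkyl-2,5-dimethoxybenzoquinones and selective for the methoxy group flanked by the chain, comes back to the route at 13; any regioisomer would be removed by chromatography.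

**Second: step 2.** The free Et2NH and LiOMe that accompany the acetylide can attack the vinylogous ester of 6, and 9 is prone to acid-triggered rearrangement. Fallback: set out from 6 and install the methoxy group after ring expansion. Ethynylmagnesium bromide (THF, −78 °C) adds to the same carbonyl to give 3-tert-butoxy-4-ethynyl-4-hydroxy-2-pentadecylcyclobut-2-en-1-one F3. Thermolysis in toluene (100 °C) gives 2-tert-butoxy-3-pentadecylcyclohexa-2,5-diene-1,4-dione F4. Methanol then adds conjugately at C5, the position β to the carbonyl that is not deactivated as a vinylogous ester (MeOH, catalytic ZnCl2, rt), to give 2-tert-butoxy-5-methoxy-3-pentadecylbenzene-1,4-diol F5. Ag2O re-oxidises this in the same flask and the route is rejoined at 12.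

**Third: step 1.** A long-chain Grignard reagent may reduce or add twice, and the surviving tert-butyl ester sees one equivalent of CF3CO2H. Fallback: set out from 2 and bring the chain in as an acetylide. Lithium pentadec-1-ynide (commercial 1-pentadecyne, n-BuLi, THF, −78 °C) adds to 2, and an NH4Cl quench gives 2,3-di-tert-butoxy-4-hydroxy-4-(pentadec-1-yn-1-yl)cyclobut-2-en-1-one F6. Treatment with (CF3CO)2O (−78 to 0 °C) effects the same transposition to 3-tert-butoxy-4-(pentadec-1-yn-1-yl)cyclobut-3-ene-1,2-dione F7. Hydrogenation (H2, 1 atm, Pd/C, EtOAc) saturates the alkyne but not the tetrasubstituted push–pull ring alkene, and comes back to the route at 6.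

## Further compounds

F1 | step 3 | 1,2,4,5-tetramethoxy-3-pentadecylbenzene | CCCCCCCCCCCCCCCc1c(OC)c(OC)cc(OC)c1OC
F2 | step 3 | 2,5-dimethoxy-3-pentadecylcyclohexa-2,5-diene-1,4-dione | CCCCCCCCCCCCCCCC1=C(OC)C(=O)C=C(OC)C1=O
F3 | step 2 | 3-tert-butoxy-4-ethynyl-4-hydroxy-2-pentadecylcyclobut-2-en-1-one (racemic) | CCCCCCCCCCCCCCCC1=C(OC(C)(C)C)C(O)(C#C)C1=O
F4 | step 2 | 2-tert-butoxy-3-pentadecylcyclohexa-2,5-diene-1,4-dione | CCCCCCCCCCCCCCCC1=C(OC(C)(C)C)C(=O)C=CC1=O
F5 | step 2 | 2-tert-butoxy-5-methoxy-3-pentadecylbenzene-1,4-diol | CCCCCCCCCCCCCCCc1c(OC(C)(C)C)c(O)cc(OC)c1O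
F6 | step 1 | 2,3-di-tert-butoxy-4-hydroxy-4-(pentadec-1-yn-1-yl)cyclobut-2-en-1-one (racemic) | CCCCCCCCCCCCCC#CC1(O)C(OC(C)(C)C)=C(OC(C)(C)C)C1=O
F7 | step 1 | 3-tert-butoxy-4-(pentadec-1-yn-1-yl)cyclobut-3-ene-1,2-dione | CCCCCCCCCCCCCC#CC1=C(OC(C)(C)C)C(=O)C1=O
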